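**Retrosynthetic overview**

1. The strategy rests on the pyran ring of the 2H-chromene, O1–C2(CH3)2–C3=C4 fused to the arene: C2 carries two methyl groups and the aryl-bound oxygen, which is a coumarin lactone O1–C2(=O)–C3=C4 after two methyl additions. Hence 20 ← bis-silyl chromene 19 ← Z-diol 18 ← coumarin 16.
2. 16 ← C(sp2)–O disconnection of the enol ether: (S)-alcohol 6 plus Z-vinyl iodide 15, joined by stereoretentive copper-catalysed O-vinylation.
3. 6 ← 6-acetyl-7-methoxycoumarin 5 (asymmetric transfer hydrogenation sets S) ← Pechmann condensation of 2,4-dihydroxyacetophenone with malic acid.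
4. 15 ← copper-catalysed anti-arylmagnesiation and iodination of propargyl alcohol with the Grignard reagent from 2-iodo-5-methylphenol; this fixes the alkene geometry.
5. Ring order: both benzene rings are bought; the lactone ring is made in step 1, carried as the masked pyran, opened in step 9 and reclosed as the 2,2-dimethylpyran in step 10.

Key step: step 9

Remark on the chemistry: racemic malic acid serves as compound 2 because its stereocentre is lost on decarbonylation, propargyl alcohol supplies the three enol ether carbons, and both hydroxyl groups of the side chain are carried as triisopropylsilyl ethers.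

**Route**

Step 1
Reactants: 1 2,4-dihydroxyacetophenone; 2 malic acid
Product: 4 6-acetyl-7-hydroxycoumarin, via formylacetic acid 3 (not isolated)
Conditions: conc. H2SO4, 100 °C
Reagents that add atoms: none
Why: Pechmann coumarin synthesis: H2SO4 decarbonylates malic acid to formylacetic acid, which condenses at C5 of the resorcinol ring (ortho to the free 4-OH, para to the chelated 2-OH) and lactonises through the 4-OH, so the acetyl group should end up at C6 and the hydroxyl at C7.

Step 2
Reactants: 4 6-acetyl-7-hydroxycoumarin
Product: 5 6-acetyl-7-methoxycoumarin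
Conditions: MeI, K2CO3, acetone, reflux
Reagents that add atoms: iodomethane, CI
Why: Williamson O-methylation of the phenoxide; the lactone and the aryl ketone are inert to carbonate in acetone.

Step 3
Reactants: 5 6-acetyl-7-methoxycoumarin
Product: 6 (S)-6-(1-hydroxyethyl)-7-methoxycoumarin
Conditions: RuCl(p-cymene)[(S,S)-TsDPEN] (1 mol%), HCO2H/Et3N (5:2), EtOAc, 40 °C
Reagents that add atoms: none
Why: Noyori asymmetric transfer hydrogenation of an aryl methyl ketone; the (S,S)-ligand delivers hydride to the face that gives the S carbinol through the aryl/CH–π transition state, and the conjugated lactone is not reduced.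

Step 4
Reactants: 7 2-iodo-5-methylphenol
Product: 8 1-iodo-2-(methoxymethoxy)-4-methylbenzene
Conditions: MOMCl, iPr2NEt, CH2Cl2, 0 °C to rt
Reagents that add atoms: chloromethyl methyl ether, COCCl
Why: O-alkylation of the phenol to its methoxymethyl acetal, chosen because this group cannot migrate to carbon in the ortho-magnesiated arene of step 5.

Step 5
Reactants: 8 1-iodo-2-(methoxymethoxy)-4-methylbenzene; 9 propargyl alcohol
Product: 13 (Z)-3-iodo-2-[2-(methoxymethoxy)-4-methylphenyl]prop-2-en-1-ol, via aryl Grignard reagent 10 (not isolated), via chloromagnesium propargyl alkoxide 11 (not isolated), via alkenylmagnesium chelate 12 (not isolated)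
Conditions: 8, Mg, THF, rt; 9, iPrMgCl (1.0 equiv), THF, 0 °C; combine, CuI (10 mol%), 0 °C to rt; then I2, THF, −20 °C to rt
Reagents that add atoms: iodine, II
Why: Duboudin-type copper-catalysed anti-arylmagnesiation of the propargyl alkoxide puts the aryl group on C2 and magnesium on C3 inside a five-membered oxamagnesacycle, so iodinolysis with retention should give the iodide cis to CH2OH (Z).

Step 6
Reactants: 13 (Z)-3-iodo-2-[2-(methoxymethoxy)-4-methylphenyl]prop-2-en-1-ol
Product: 14 2-[(Z)-3-hydroxy-1-iodoprop-1-en-2-yl]-5-methylphenol
Conditions: conc. HCl (cat.), MeOH, 40 °C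
Reagents that add atoms: none
Why: Acid-catalysed acetal exchange with methanol cleaves the aryl methoxymethyl ether; the vinyl iodide and the primary allylic alcohol tolerate dilute acid, and no acid-labile group is present yet.

Step 7
Reactants: 14 2-[(Z)-3-hydroxy-1-iodoprop-1-en-2-yl]-5-methylphenol
Product: 15 (Z)-vinyl iodide with both hydroxyl groups as triisopropylsilyl ethers
Conditions: TIPSOTf (2.4 equiv), 2,6-lutidine, CH2Cl2, 0 °C to rt
Reagents that add atoms: triisopropylsilyl triflate, CC(C)[Si](OS(=O)(=O)C(F)(F)F)(C(C)C)C(C)C
Why: Silylation of phenol and primary alcohol with a silyl triflate; the bulky aryl silyl ether should withstand carbonate at 90 °C in step 8, and both groups fall to fluoride at the end.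

Step 8
Reactants: 6 (S)-6-(1-hydroxyethyl)-7-methoxycoumarin; 15 (Z)-vinyl iodide with both hydroxyl groups as triisopropylsilyl ethers
Product: 16 7-methoxycoumarin carrying the S-configured Z-enol ether side chain at C6
Conditions: CuI (10 mol%), 3,4,7,8-tetramethyl-1,10-phenanthroline (20 mol%), Cs2CO3, PhMe, 90 °C
Reagents that add atoms: none
Why: Ullmann-type copper-catalysed C–O cross-coupling of an alcohol with a vinyl iodide proceeds with retention of alkene geometry and never breaks the carbinol C–O bond, so the Z geometry of 15 and the S centre of 6 should both be transferred.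

Step 9
Reactants: 16 7-methoxycoumarin carrying the S-configured Z-enol ether side chain at C6
Product: 18 Z-configured ortho-(3-hydroxy-3-methylbut-1-enyl)phenol with the complete side chain, via Z-enone phenoxide 17 (not isolated)
Conditions: MeLi (4 equiv), CeCl3 (anhydrous, 4 equiv), THF, −78 °C; then pH 7 phosphate buffer
Reagents that add atoms: methyllithium, C[Li]
Why: Methylcerium dichloride, formed from MeLi and CeCl3, adds to the lactone carbonyl of 16; the tetrahedral alkoxide collapses with loss of the aryl oxide to the Z-configured methyl enone phenoxide 17, and a second equivalent adds 1,2 to that ketone, so both C2–CH3 bonds are made in one operation. The closest known reaction type is the double addition of methyl Grignard, methyllithium or organocerium reagents to coumarins on the way to 2,2-dimethyl-2H-chromenes. No ring is closed and no stereocentre is created here; the pyran is only unmasked as its open Z-diol. The step needs 1,2- over 1,4-selectivity at both carbonyl stages and no enolisation of the intermediate methyl ketone, which the weakly basic, oxophilic organocerium reagent secures, while the Z geometry is inherited from the ring C3=C4 bond. The substrate has no other carbonyl group, and the silyl ethers, the enol ether and the S benzylic ether are inert to the reagent at −78 °C; the neutral buffer quench keeps the acid-sensitive diol intact, and any closure to 19 that begins on work-up is harmless.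

Step 10
Reactants: 18 Z-configured ortho-(3-hydroxy-3-methylbut-1-enyl)phenol with the complete side chain
Product: 19 bis-silylated 7-methoxy-2,2-dimethyl-2H-chromene with the S-configured Z-enol ether side chain at C6
Conditions: silica gel, CH2Cl2, rt
Reagents that add atoms: none
Why: Cyclodehydration: the tertiary allylic alcohol ionises on the weakly acidic surface to an allyl cation stabilised by the ortho oxygen and the para methoxy group (a protonated ortho-quinone methide), which the cis-disposed phenol captures in a six-membered closure, under conditions that should be too mild to protonate the enol ether or ionise the benzylic ether.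

Step 11
Reactants: 19 bis-silylated 7-methoxy-2,2-dimethyl-2H-chromene with the S-configured Z-enol ether side chain at C6
Product: 20 target compound CNP0279099.1
Conditions: TBAF (2.5 equiv), THF, 0 °C to rt; pH 7 buffer work-up
Reagents that add atoms: none
Why: Fluoride-mediated cleavage of the aryl and the primary alkyl silyl ether under non-acidic conditions, which should leave the enol ether, the benzylic ether, the chromene alkene and the S centre untouched.

**Compound list**

1 | 2,4-dihydroxyacetophenone | CC(=O)c1ccc(O)cc1O | starting material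
2 | malic acid (racemic) | OC(CC(=O)O)C(=O)O | starting material
3 | formylacetic acid (3-oxopropanoic acid) | O=CCC(=O)O | intermediate
4 | 6-acetyl-7-hydroxycoumarin | CC(=O)c1cc2C=CC(=O)Oc2cc1O | intermediate
5 | 6-acetyl-7-methoxycoumarin | COc1cc2OC(=O)C=Cc2cc1C(C)=O | intermediate
6 | (S)-6-(1-hydroxyethyl)-7-methoxycoumarin | COc1cc2OC(=O)C=Cc2cc1[C@H](C)O | intermediate
7 | 2-iodo-5-methylphenol | Cc1ccc(I)c(O)c1 | starting material
8 | 1-iodo-2-(methoxymethoxy)-4-methylbenzene | COCOc1cc(C)ccc1I | intermediate
9 | propargyl alcohol (prop-2-yn-1-ol) | C#CCO | starting material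
10 | [2-(methoxymethoxy)-4-methylphenyl]magnesium iodide | COCOc1cc(C)ccc1[Mg]I | intermediate
11 | chloromagnesium prop-2-yn-1-olate | C#CCO[Mg]Cl | intermediate
12 | 4-[2-(methoxymethoxy)-4-methylphenyl]-2,5-dihydro-1,2-oxamagnesole (magnesium on the alkene carbon cis to CH2O) | COCOc1cc(C)ccc1C1=C[Mg]OC1 | intermediate
13 | (Z)-3-iodo-2-[2-(methoxymethoxy)-4-methylphenyl]prop-2-en-1-ol | I/C=C(\CO)c1ccc(C)cc1OCOC | intermediate
14 | 2-[(Z)-3-hydroxy-1-iodoprop-1-en-2-yl]-5-methylphenol | I/C=C(\CO)c1ccc(C)cc1O | intermediate
15 | triisopropyl{2-[(Z)-1-iodo-3-(triisopropylsilyloxy)prop-1-en-2-yl]-5-methylphenoxy}silane | I/C=C(\CO[Si](C(C)C)(C(C)C)C(C)C)c1ccc(C)cc1O[Si](C(C)C)(C(C)C)C(C)C | intermediate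
16 | 7-methoxy-6-[(S)-1-{[(Z)-2-(4-methyl-2-triisopropylsilyloxyphenyl)-3-(triisopropylsilyloxy)prop-1-enyl]oxy}ethyl]coumarin | COc1cc2OC(=O)C=Cc2cc1[C@H](C)O/C=C(\CO[Si](C(C)C)(C(C)C)C(C)C)c1ccc(C)cc1O[Si](C(C)C)(C(C)C)C(C)C | intermediate
17 | Z-enone from the first methyl addition (a metal phenoxide in the flask, drawn as the phenol) | COc1cc(O)c(/C=C\C(C)=O)cc1[C@H](C)O/C=C(\CO[Si](C(C)C)(C(C)C)C(C)C)c1ccc(C)cc1O[Si](C(C)C)(C(C)C)C(C)C | intermediate
18 | Z-configured 2-(3-hydroxy-3-methylbut-1-enyl)-5-methoxyphenol carrying the S-configured bis-silylated Z-enol ether side chain at C4 | COc1cc(O)c(/C=C\C(C)(C)O)cc1[C@H](C)O/C=C(\CO[Si](C(C)C)(C(C)C)C(C)C)c1ccc(C)cc1O[Si](C(C)C)(C(C)C)C(C)C | intermediate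
19 | bis(triisopropylsilyl) ether of the target: 7-methoxy-2,2-dimethyl-2H-chromene with the S-configured Z-enol ether side chain at C6 | COc1cc2c(cc1[C@H](C)O/C=C(\CO[Si](C(C)C)(C(C)C)C(C)C)c1ccc(C)cc1O[Si](C(C)C)(C(C)C)C(C)C)C=CC(C)(C)O2 | intermediate
20 | CNP0279099.1: 2-[(Z)-3-hydroxy-1-{[(S)-1-(7-methoxy-2,2-dimethyl-2H-chromen-6-yl)ethyl]oxy}prop-1-en-2-yl]-5-methylphenol | COc1cc2c(cc1[C@H](C)O/C=C(\CO)c1ccc(C)cc1O)C=CC(C)(C)O2 | target

**Step count**

Total step count: 11. Longest linear sequence: 8 steps (steps 4, 5, 6, 7, 8, 9, 10, 11, from 2-iodo-5-methylphenol).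

**Steps most likely to fail**

Step 8. The C–O bond may form slowly between the hindered secondary benzylic alcohol and the trisubstituted vinyl iodide. During that time, carbonate or alkoxide could open the lactone or strip the aryl silyl ether, and the freed phenoxide would then close onto the vinyl iodide. The fallback reverses the polarity of the vinyl partner and avoids carbonate and heat. It sets out from 15: Miyaura borylation (B2pin2, PdCl2(PPh3)2, PPh3, KOPh, PhMe, 50 °C) should give with retention the Z-alkenyl pinacol boronate F1. Oxidative copper-mediated etherification of 6 with an excess of F1 under Chan–Lam–Evans conditions (Cu(OAc)2, Et3N, 4 Å MS, CH2Cl2, air, rt) then forms the same enol ether bond and comes back to the route at 16.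

Step 9. Conjugate addition to the coumarin or to the intermediate enone, arrest at the ketone stage through enolisation, or attack of the basic reagent on the aryl silyl ether may compete with the double 1,2-addition. The fallback performs the same lactone-to-carbinol conversion before the side chain is present. It sets out from 6: excess MeLi/CeCl3 in THF at −78 °C should give the triol F2, which closes on silica gel to (S)-1-(7-methoxy-2,2-dimethyl-2H-chromen-6-yl)ethanol F3. Copper-catalysed vinylation of F3 with 15 under the conditions of step 8, now without a lactone in the molecule, comes back to the route at 19.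

Step 1. The chelated, deactivated ketophenol may sulfonate and char in hot H2SO4 before it condenses, and ring attack may be split between C5 and C3. The fallback installs the acetyl group by cross-coupling on a coumarin whose Pechmann step is better behaved. It sets out from 2 and commercial 4-bromoresorcinol F4: Pechmann condensation (conc. H2SO4, 100 °C) gives 6-bromo-7-hydroxycoumarin F5, and methylation (MeI, K2CO3, acetone) gives 6-bromo-7-methoxycoumarin F6. Stille coupling with tributyl(1-ethoxyvinyl)stannane (Pd(PPh3)4, PhMe, 100 °C) gives 6-(1-ethoxyvinyl)-7-methoxycoumarin F7, and hydrolysis with dilute aqueous HCl in THF comes back to the route at 5.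

**Further compounds**

F1 | step 8 | 2-{(Z)-2-[4-methyl-2-(triisopropylsilyloxy)phenyl]-3-(triisopropylsilyloxy)prop-1-enyl}-4,4,5,5-tetramethyl-1,3,2-dioxaborolane | CC1(C)OB(/C=C(\CO[Si](C(C)C)(C(C)C)C(C)C)c2ccc(C)cc2O[Si](C(C)C)(C(C)C)C(C)C)OC1(C)C
F2 | step 9 | 2-[(Z)-3-hydroxy-3-methylbut-1-enyl]-4-[(S)-1-hydroxyethyl]-5-methoxyphenol | COc1cc(O)c(/C=C\C(C)(C)O)cc1[C@H](C)O
F3 | step 9 | (S)-1-(7-methoxy-2,2-dimethyl-2H-chromen-6-yl)ethanol | COc1cc2OC(C)(C)C=Cc2cc1[C@H](C)O
F4 | step 1 | 4-bromoresorcinol | Oc1ccc(Br)c(O)c1
F5 | step 1 | 6-bromo-7-hydroxycoumarin | Oc1cc2OC(=O)C=Cc2cc1Br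
F6 | step 1 | 6-bromo-7-methoxycoumarin | COc1cc2OC(=O)C=Cc2cc1Br
F7 | step 1 | 6-(1-ethoxyvinyl)-7-methoxycoumarin | CCOC(=C)c1cc2C=CC(=O)Oc2cc1OC
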